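Retrosynthetic cuts, in order: the 5/5''-O-methyl and 4'/4'''-O-benzyl masks, then O1–C2 and O1''–C2'' of the two rings C, then C3–C4 and C3''–C4'', and last the C8–C8'' biaryl bond.
Enabling feature: in each half, C4 is an acyl carbon on C4a of ring A, between the oxygen-bearing carbons C5 and C8a. C3 is a CH between that carbonyl and C2, the carbon that holds ring B. C3–C4 is therefore a benzoate-carbonyl to ketone-α-carbon bond, and the twofold symmetry lets one C14 biaryl diester take up two copies of one C8 aryl methyl ketone (C30 in all).
Forward order: rings A and B are bought. The ring A salicylate is iodinated at the future C8 and its phenol (future O1) is masked as a MOM ether. Ullmann coupling makes C8–C8'', a twofold Claisen acylation makes C3–C4 and C3''–C4'', acid closes both rings C in one operation, and BCl3 frees the four phenols.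
Regiochemistry of closure: only the oxygen on C8a carries an acid-labile group, while C5–O stays a methyl ether. Ring C can therefore form only through the oxygen next to C8, and the 8,8'' linkage cannot become 6,6''.
Stereochemistry: there is no stereocentre. The only stereogenic element, the C8–C8'' axis, arises without control in the Ullmann step.

Key step: step 4

Assumption: the target string carries no descriptor for the C8–C8'' axis, so the racemic atropisomer mixture is taken as the goal.

Step 1
Reactants: 1 methyl 2-hydroxy-4,6-dimethoxybenzoate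
Product: 2 methyl 2-hydroxy-3-iodo-4,6-dimethoxybenzoate
Conditions: NIS (1.0 equiv), CF3CO2H (cat.), MeCN, 0 °C → rt
Reagents that add atoms: N-iodosuccinimide, O=C1CCC(=O)N1I
Why: Electrophilic aromatic iodination with acid-activated NIS should go to C3, which is ortho to the chelated free phenol and has only the small OH and one rotatable OCH3 beside it, whereas C5 is shielded by two methoxy groups of which the C6 one must turn its methyl towards C5; the corresponding 2-hydroxy-4,6-dimethoxyphenyl ketone is known to iodinate at the same site.

Step 2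
Reactants: 2 methyl 2-hydroxy-3-iodo-4,6-dimethoxybenzoate; 3 chloromethyl methyl ether
Product: 5 methyl 3-iodo-4,6-dimethoxy-2-(methoxymethoxy)benzoate, via sodium phenoxide 4 (not isolated)
Conditions: NaH (1.2 equiv), DMF, 0 °C; then 3 (1.4 equiv), 0 °C → rt
Reagents that add atoms: chloromethyl methyl ether 3, COCCl
Why: Williamson-type O-alkylation, in which irreversible deprotonation by NaH breaks the hydrogen bond to the ester and the free phenoxide 4 is captured by the very reactive α-chloro ether, the standard way to protect chelated and flanked phenols.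

Step 3
Reactants: 5 methyl 3-iodo-4,6-dimethoxy-2-(methoxymethoxy)benzoate (two molecules)
Product: 6 dimethyl 4,4',6,6'-tetramethoxy-2,2'-bis(methoxymethoxy)biphenyl-3,3'-dicarboxylate (racemic)
Conditions: activated Cu powder (8 equiv), DMF, 150 °C, argon
Reagents that add atoms: none
Why: Classical Ullmann reductive homocoupling, in which an arylcopper species formed at the C–I bond couples with a second aryl iodide; 2,6-dialkoxyaryl iodides of the phloroglucinol type are established substrates, the neutral medium leaves ester and acetal groups alone, and the tetra-ortho-substituted axis forms as a racemate.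

Step 4
Reactants: 6 dimethyl 4,4',6,6'-tetramethoxy-2,2'-bis(methoxymethoxy)biphenyl-3,3'-dicarboxylate; 7 1-[4-(benzyloxy)phenyl]ethanone
Product: 9 1,1'-[4,4',6,6'-tetramethoxy-2,2'-bis(methoxymethoxy)biphenyl-3,3'-diyl]bis{3-[4-(benzyloxy)phenyl]propane-1,3-dione}, via lithium enolate 8 (not isolated)
Conditions: 7 (5 equiv), LiN(SiMe3)2 (8 equiv), THF, −78 → 0 °C; then 6, 0 → 60 °C; AcOH quench
Reagents that add atoms: none
Why: This is a crossed Claisen condensation run twice in one flask: enolate 8 attacks each ester carbonyl of 6, the tetrahedral adduct expels methoxide, and the 1,3-diketone so formed is deprotonated at once by the surplus amide base, which makes each acylation irreversible. The closest known reaction is the acylation of acetophenone lithium enolates by 2-alkoxybenzoates, the diketone entry to flavones. No ring is closed and no stereocentre is made, and the axis set in step 3 is untouched. The selectivity needed is C-acylation of a di-ortho-substituted, electron-rich ester in preference to ketone self-condensation; complete deprotonation of 7 with more base than ketone leaves no neutral ketone for aldol addition, so the mixture can be warmed until the slow esters are consumed. In 6 the ester carbonyl is twisted out of conjugation with ring A, which restores some electrophilicity, and the neighbouring OCH2OCH3 and OCH3 oxygens can bind lithium and hold the enolate near the carbonyl carbon. Compound 6 has no enolisable position and its two esters are equivalent, so only mono- and bis-acylation compete, and the excess of 8 drives the reaction to the bis-adduct.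

Step 5
Reactants: 9 1,1'-[4,4',6,6'-tetramethoxy-2,2'-bis(methoxymethoxy)biphenyl-3,3'-diyl]bis{3-[4-(benzyloxy)phenyl]propane-1,3-dione}
Product: 11 2,2'-bis[4-(benzyloxy)phenyl]-5,5',7,7'-tetramethoxy-4H,4'H-[8,8'-bichromene]-4,4'-dione, via bis(phenol) bis(diketone) 10 (not isolated)
Conditions: conc. HCl, MeOH–THF (1:1), 60 °C
Reagents that add atoms: none
Why: Acid-catalysed acetal exchange frees only the two C8a phenols, each of which adds to the ring B carbonyl (future C2) and loses water as in the last stage of the diketone flavone synthesis, while methanol takes up the formaldehyde unit as its dimethyl acetal and the aryl benzyl and methyl ethers tolerate methanolic HCl at this temperature.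

Step 6
Reactants: 11 2,2'-bis[4-(benzyloxy)phenyl]-5,5',7,7'-tetramethoxy-4H,4'H-[8,8'-bichromene]-4,4'-dione
Product: 12 5,5'-dihydroxy-2,2'-bis(4-hydroxyphenyl)-7,7'-dimethoxy-4H,4'H-[8,8'-bichromene]-4,4'-dione (7,7''-di-O-methylcupressuflavone, target)
Conditions: BCl3 (1 M in CH2Cl2, 10 equiv), pentamethylbenzene (6 equiv), CH2Cl2, −78 °C → rt; then H2O
Reagents that add atoms: none
Why: Chelation-controlled ether cleavage, in which BCl3 bridges the C4 carbonyl and the peri 5-methoxy oxygen in a six-membered chelate so that chloride removes only that methyl group, the unchelated 7-methoxy groups stay, and the same Lewis acid cleaves the aryl benzyl ethers with pentamethylbenzene as a non-basic trap that keeps the benzyl cation off C6 of ring A.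

Compound list
1 | methyl 2-hydroxy-4,6-dimethoxybenzoate | COC(=O)c1c(O)cc(OC)cc1OC | starting material
2 | methyl 2-hydroxy-3-iodo-4,6-dimethoxybenzoate | COC(=O)c1c(O)c(I)c(OC)cc1OC | intermediate
3 | chloromethyl methyl ether | COCCl | starting material
4 | sodium 2-iodo-3,5-dimethoxy-6-(methoxycarbonyl)phenolate (not isolated) | [Na+].COC(=O)c1c([O-])c(I)c(OC)cc1OC | intermediate
5 | methyl 3-iodo-4,6-dimethoxy-2-(methoxymethoxy)benzoate | COCOc1c(I)c(OC)cc(OC)c1C(=O)OC | intermediate
6 | dimethyl 4,4',6,6'-tetramethoxy-2,2'-bis(methoxymethoxy)biphenyl-3,3'-dicarboxylate (racemic axis) | COCOc1c(C(=O)OC)c(OC)cc(OC)c1-c1c(OC)cc(OC)c(C(=O)OC)c1OCOC | intermediate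
7 | 1-[4-(benzyloxy)phenyl]ethanone | CC(=O)c1ccc(OCc2ccccc2)cc1 | starting material
8 | lithium 1-[4-(benzyloxy)phenyl]ethenolate (not isolated) | [Li+].C=C([O-])c1ccc(OCc2ccccc2)cc1 | intermediate
9 | 1,1'-[4,4',6,6'-tetramethoxy-2,2'-bis(methoxymethoxy)biphenyl-3,3'-diyl]bis{3-[4-(benzyloxy)phenyl]propane-1,3-dione} | COCOc1c(C(=O)CC(=O)c2ccc(OCc3ccccc3)cc2)c(OC)cc(OC)c1-c1c(OC)cc(OC)c(C(=O)CC(=O)c2ccc(OCc3ccccc3)cc2)c1OCOC | intermediate
10 | 1,1'-(2,2'-dihydroxy-4,4',6,6'-tetramethoxybiphenyl-3,3'-diyl)bis{3-[4-(benzyloxy)phenyl]propane-1,3-dione} (not isolated) | COc1cc(OC)c(C(=O)CC(=O)c2ccc(OCc3ccccc3)cc2)c(O)c1-c1c(OC)cc(OC)c(C(=O)CC(=O)c2ccc(OCc3ccccc3)cc2)c1O | intermediate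
11 | 2,2'-bis[4-(benzyloxy)phenyl]-5,5',7,7'-tetramethoxy-4H,4'H-[8,8'-bichromene]-4,4'-dione | COc1cc(OC)c2c(=O)cc(-c3ccc(OCc4ccccc4)cc3)oc2c1-c1c(OC)cc(OC)c2c(=O)cc(-c3ccc(OCc4ccccc4)cc3)oc12 | intermediate
12 | 5,5'-dihydroxy-2,2'-bis(4-hydroxyphenyl)-7,7'-dimethoxy-4H,4'H-[8,8'-bichromene]-4,4'-dione | COc1cc(O)c2c(=O)cc(-c3ccc(O)cc3)oc2c1-c1c(OC)cc(O)c2c(=O)cc(-c3ccc(O)cc3)oc12 | target

Total step count: 6. Longest linear sequence: 6 steps (1 → 2 → 5 → 6 → 9 → 11 → 12).

Steps most likely to fail

Step 4. Addition to the crowded ester carbonyls may be so slow that the reaction stalls after one acylation, or the enolate decays on long heating. The fallback sets out from 6 and comes back at 9; it keeps the C3–C4 bond formation but replaces methoxide by a far better leaving group. Compound 6 would be saponified (KOH, aq. DMSO, 100 °C, then careful acidification with cold dilute HCl) to 4,4',6,6'-tetramethoxy-2,2'-bis(methoxymethoxy)biphenyl-3,3'-dicarboxylic acid F1. This acid would be activated under neutral, MOM-compatible conditions (1,1'-carbonyldiimidazole, THF, rt → 40 °C) to the bis(acyl imidazolide) [4,4',6,6'-tetramethoxy-2,2'-bis(methoxymethoxy)biphenyl-3,3'-diyl]bis(1H-imidazol-1-ylmethanone) F2. Treatment of F2 with enolate 8 (THF, −78 → 0 °C), a known C-acylation of ketone lithium enolates, should then give 9 without heating.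

Step 3. Protodeiodination and incomplete coupling may take over, because both positions next to the C–I carbon are occupied and the ring is electron-rich. The fallback sets out from 5 and comes back at 6; it replaces the copper-mediated reductive coupling by a palladium-catalysed cross-coupling of two differently functionalised halves. One half of 5 would undergo Miyaura borylation (B2pin2, KOAc, Pd(OAc)2/SPhos, dioxane, 100 °C) to methyl 4,6-dimethoxy-2-(methoxymethoxy)-3-(4,4,5,5-tetramethyl-1,3,2-dioxaborolan-2-yl)benzoate F3. This boronate would be joined to the other half of 5 by Suzuki–Miyaura coupling (Pd(OAc)2/SPhos, K3PO4, toluene–H2O, 100 °C) to give 6.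

Step 1. Site selectivity between C3 and C5 may be poor, and the very electron-rich ring may take up a second iodine. The fallback sets out from 1 and comes back at 6; it avoids halogenation altogether. Oxidative ortho–ortho phenol coupling of 1 (FeCl3 on SiO2, solvent-free or in CH2Cl2, rt), a reaction known for the corresponding 2-hydroxy-4,6-dimethoxyphenyl ketone, should give dimethyl 2,2'-dihydroxy-4,4',6,6'-tetramethoxybiphenyl-3,3'-dicarboxylate F4. Both phenols of F4 would then be protected (NaH, DMF, 0 °C; then 3) to give 6.

Further compounds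
F1 | step 4 | 4,4',6,6'-tetramethoxy-2,2'-bis(methoxymethoxy)biphenyl-3,3'-dicarboxylic acid | COCOc1c(C(=O)O)c(OC)cc(OC)c1-c1c(OC)cc(OC)c(C(=O)O)c1OCOC
F2 | step 4 | [4,4',6,6'-tetramethoxy-2,2'-bis(methoxymethoxy)biphenyl-3,3'-diyl]bis(1H-imidazol-1-ylmethanone) | COCOc1c(C(=O)n2ccnc2)c(OC)cc(OC)c1-c1c(OC)cc(OC)c(C(=O)n2ccnc2)c1OCOC
F3 | step 3 | methyl 4,6-dimethoxy-2-(methoxymethoxy)-3-(4,4,5,5-tetramethyl-1,3,2-dioxaborolan-2-yl)benzoate | COCOc1c(B2OC(C)(C)C(C)(C)O2)c(OC)cc(OC)c1C(=O)OC
F4 | step 1 | dimethyl 2,2'-dihydroxy-4,4',6,6'-tetramethoxybiphenyl-3,3'-dicarboxylate | COC(=O)c1c(O)c(-c2c(O)c(C(=O)OC)c(OC)cc2OC)c(OC)cc1OC
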